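**Retrosynthetic overview**

1. Last skeletal bonds: the lactone C7–O bond and the C16–O acetate are formed together by a palladium-catalysed 1,4-carboxy-acetoxylation of a ring B diene acid. This closes lactone ring C, sets C7 and fixes the C5=C6 geometry.
2. The diene acid (ten-membered ring B, Z-C6=C7, exocyclic C5=C16) comes from an acyclic enyne acid by ethylene enyne metathesis followed by ring-closing metathesis.
3. C8 and C17 come from a chelation-controlled propanoate aldol on a vinyl ketone; C9 and C10 come from an amide-enolate [2,3]-Wittig shift across ring A (C12–O to C10–C9).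
4. Ring A with C1, C2 and C14 comes from (S)-carvone: α′-acylation and methylation, Criegee degradation of isopropenyl to C14–O, CBS reduction at C2, then epoxidation and Wharton transposition to the C12 allylic alcohol.
5. Ring order: A (chiral pool), then B (metathesis), then C (C–O bond formation); end game is acetonide to acetates, then MOM removal.

Assumption: briarane numbering is used for locants (C1 quaternary ring-fusion carbon with methyl C15, C2–C9 around ring B, C10 ring-fusion CH, C11–C14 in ring A, C16 on C5, C17(C18)–C19 the lactone carbons, C20 on C11), β is the face of ring A that carries C15, and conjugate bases of numbered compounds and work-up-labile metal adducts are named in the step text instead of being numbered.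

**Route**

Step 1
Reactants: 1 (S)-(+)-carvone; 2 5-(trimethylsilyl)pent-4-ynoic acid
Product: 4 6-acylcarvone β-diketone, via acid chloride 3 (not isolated)
Conditions: 2, (COCl)2, cat. DMF, CH2Cl2, 0 °C → rt, evaporate; 1 (2.1 equiv), LiN(i-Pr)2 (2.0 equiv), THF, −78 °C; then 3 in THF, −78 → −40 °C; aq. NH4Cl
Reagents that add atoms: none
Why: Kinetic α′-deprotonation of the enone and Claisen-type C-acylation by the acid chloride give the β-diketone; the second equivalent of enolate takes up the acidic proton of the product, which suppresses O-acylation and double acylation.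

Step 2
Reactants: 4 6-acylcarvone β-diketone
Product: 5 methylated diketone (quaternary C1)
Conditions: MeI (3 equiv), K2CO3, acetone, 40 °C
Reagents that add atoms: iodomethane, CI
Why: C-alkylation of the stabilised β-diketone enolate, in which iodomethane enters anti to the neighbouring isopropenyl group (as in known 6,6-dialkylations of carvone), sets C1 with the methyl trans and the acyl chain cis to the future C14 oxygen.

Step 3
Reactants: 5 methylated diketone
Product: 8 C14 acetate diketone, via methoxy hydroperoxide 6 (not isolated), via peracetate 7 (not isolated)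
Conditions: O3, CH2Cl2–MeOH 4:1, −78 °C; Ar purge; then Ac2O, Et3N, 4-(dimethylamino)pyridine (cat.), −78 → 25 °C
Reagents that add atoms: ozone, [O-][O+]=O; methanol, CO
Why: Criegee rearrangement, in which ozone cleaves only the isopropenyl olefin (enone and silylalkyne are deactivated) and the peracetate rearranges with retention, so C14 carries the acetate where the isopropenyl group was (ester oxygen from ozone, carbonyl oxygen from methanol after demethylation of the dioxycarbenium ion by acetate).

Step 4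
Reactants: 8 C14 acetate diketone
Product: 9 C2 alcohol (2R)
Conditions: (S)-1-methyl-3,3-diphenyltetrahydro-1H,3H-pyrrolo[1,2-c][1,3,2]oxazaborole (C18H20BNO, 0.3 equiv), catecholborane (1.5 equiv), toluene, −78 °C; MeOH quench, aq. NaHCO3
Reagents that add atoms: none
Why: Corey–Bakshi–Shibata reduction, in which the unconjugated C2 ketone (tert-alkyl versus CH2 flank) reacts faster than the doubly hindered conjugated ketone and the (S)-oxazaborolidine sets 2R under reagent control, while catecholborane at −78 °C leaves the alkyne alone.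

Step 5
Reactants: 9 C2 alcohol
Product: 11 acetonide enone, via diol 10 (not isolated)
Conditions: TsOH·H2O (0.2 equiv), MeOH, 40 °C; evaporate; then Me2C(OMe)2, acetone, 25 °C; Et3N
Reagents that add atoms: 2,2-dimethoxypropane, COC(C)(C)OC
Why: Acid-catalysed transesterification frees the C14 hydroxyl without base (methoxide would cleave the C–Si bond and threaten the β-hydroxy ketone), and ketalisation of the syn-1,3-diol gives the six-membered acetonide that protects O2 and O14 through the strongly basic steps.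

Step 6
Reactants: 11 acetonide enone
Product: 12 β-epoxy ketone
Conditions: t-BuOOH (decane solution, 3 equiv), 1,8-diazabicyclo[5.4.0]undec-7-ene (1.5 equiv), CH2Cl2, 0 → 25 °C
Reagents that add atoms: tert-butyl hydroperoxide, CC(C)(C)OO
Why: Weitz–Scheffer nucleophilic epoxidation, in which the peroxide adds to C12 axially and anti to the C14–O bond (as carvone does), gives the epoxide on the β face, and the aprotic medium keeps the silylalkyne.

Step 7
Reactants: 12 β-epoxy ketone
Product: 14 C12 allylic alcohol, via epoxy hydrazone 13 (not isolated)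
Conditions: N2H4·H2O (5 equiv), AcOH (1 equiv), i-PrOH, 0 → 25 °C, degassed
Reagents that add atoms: none
Why: Wharton transposition, in which the epoxy hydrazone fragments with loss of dinitrogen, leaves the epoxide oxygen on C12 with its β configuration and moves the olefin to C10=C11.

Step 8
Reactants: 14 C12 allylic alcohol; 15 4-(chloroacetyl)morpholine
Product: 16 allyl ether of the morpholine glycolamide
Conditions: NaH (1.2 equiv), THF, 0 °C; then 15 (1.3 equiv), Bu4NI (0.1 equiv), 0 → 25 °C
Reagents that add atoms: none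
Why: Williamson etherification of the sodium alkoxide with the α-chloro amide (iodide catalysis) puts C9 and C8 on the C12 oxygen without touching a stereocentre.

Step 9
Reactants: 16 allyl ether of the morpholine glycolamide
Product: 18 C9 MOM ether amide, via lithium alkoxide 17 (not isolated)
Conditions: LiN(i-Pr)2 (2 equiv), THF, −78 → −30 °C; then MeOCH2Cl (3 equiv), −30 → 0 °C
Reagents that add atoms: chloromethyl methyl ether, COCCl
Why: Amide-enolate [2,3]-Wittig rearrangement, which transfers the β C12–O chirality suprafacially to C10 (C9 arm β, 10S) through the envelope transition state with the amide turned away from ring A and the C1 methyl (9R), after which the alkoxide is capped in the same pot as the chelating MOM ether.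

Step 10
Reactants: 18 C9 MOM ether amide
Product: 19 vinyl ketone
Conditions: CH2=CHMgBr (3 equiv), THF, −20 → 0 °C; inverse quench into cold aq. NaHSO4
Reagents that add atoms: vinylmagnesium bromide, C=C[Mg]Br
Why: Acyl substitution of the morpholine amide by the Grignard reagent through a chelated tetrahedral magnesium adduct that collapses only on acidic quench, so the vinyl ketone is not attacked a second time and the acid quench keeps morpholine from adding to it.

Step 11
Reactants: 19 vinyl ketone; 20 methyl propanoate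
Product: 22 enyne hydroxy acid, via methyl ester 21 (not isolated)
Conditions: 20 (3.2 equiv), LiN(i-Pr)2 (3 equiv), THF, −78 °C; add 19, −78 °C, 30 min; then aq. LiOH, MeOH, −78 → 30 °C; cold 0.5 M HCl to pH 4
Reagents that add atoms: lithium hydroxide, [Li+].[OH-]
Why: Aldol addition of the (E)-lithium ester enolate under Cram-chelate control, in which lithium bridges the ketone and the C9 MOM oxygen so that attack at C8 comes from the H9 face (8R, 1,2- and not 1,4-addition at −78 °C) and the chelated chair with the C9 arm axial puts the enolate methyl syn to the new hydroxyl (17R, also the expected thermodynamic C17 epimer of the later lactone); hydroxide then saponifies the ester and removes the alkynyl silyl group in the same pot.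

Step 12
Reactants: 22 enyne hydroxy acid
Product: 24 ring B diene acid, via triene 23 (not isolated)
Conditions: second-generation Grubbs catalyst RuCl2(=CHPh)(H2IMes)(PCy3) (10 mol %), ethylene (1 atm), CH2Cl2, 25 °C; then Ar sparge, toluene (1 mM), 80 °C
Reagents that add atoms: ethylene, C=C
Why: Tandem enyne cross-metathesis with ethylene (alkyne to 2-substituted butadiene) and diene–ene ring-closing metathesis once ethylene is purged, in which ring A, the fused dioxane and the quaternary C1 and C8 centres pre-organise the two chains, the free allylic hydroxyl accelerates metathesis, and the ten-membered ring forms the new C6=C7 bond as the less strained Z olefin.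

Step 13
Reactants: 24 ring B diene acid
Product: 25 lactone 16-acetate
Conditions: Pd(OAc)2 (10 mol %), 1,4-benzoquinone (2 equiv), LiOAc (2 equiv), AcOH–acetone 1:4, 25 °C
Reagents that add atoms: acetic acid, CC(=O)O
Why: Proposed new method: divalent palladium binds the s-trans exocyclic–endocyclic diene, the C19 carboxylate adds 5-exo to C7 anti to palladium from the face opposite C9 while the C8 hydroxyl lies in the olefin plane (allylic 1,3-strain), which closes ring C trans-fused and sets 7S, the resulting η3-allyl (C6–C5–C16) is captured by acetate at the unhindered exocyclic terminus C16 to leave the ring-cis C5=C6 bond, and benzoquinone reoxidises palladium; the closest known reaction is the Bäckvall palladium-catalysed intramolecular 1,4-oxylactonisation and 1,4-diacetoxylation of cyclic 1,3-dienes, which has not been shown on a 2-substituted exocyclic–endocyclic diene inside a medium ring.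

Step 14
Reactants: 25 lactone 16-acetate
Product: 26 2,14-diol
Conditions: AcOH–H2O 4:1, 40 °C
Reagents that add atoms: none
Why: Acid hydrolysis of the acetonide (acetal cleavage) frees O2 and O14 while the MOM ether, the allylic acetate and the lactone survive.

Step 15
Reactants: 26 2,14-diol
Product: 27 triacetate MOM ether
Conditions: Ac2O (6 equiv), pyridine, 4-(dimethylamino)pyridine (0.1 equiv), CH2Cl2, 0 → 25 °C
Reagents that add atoms: acetic anhydride, CC(=O)OC(C)=O
Why: Nucleophile-catalysed acetylation of the two secondary hydroxyls, with the tertiary C8 hydroxyl inert under these conditions and O9 masked as the MOM ether.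

Step 16
Reactants: 27 triacetate MOM ether
Product: 28 CNP0322315.2 (target)
Conditions: ZnBr2 (1.5 equiv), n-PrSH (3 equiv), CH2Cl2, 0 °C
Reagents that add atoms: none
Why: Lewis acid–thiol cleavage of the MOM acetal (ZnBr2 activates the acetal, the thiol traps the oxocarbenium ion) is fast at 0 °C and leaves the three acetates, the lactone and the tertiary alcohol intact.

**Compound list**

1 | (S)-(+)-carvone, (5S)-2-methyl-5-(prop-1-en-2-yl)cyclohex-2-en-1-one | O=C1C(C)=CC[C@H](C(C)=C)C1 | starting material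
2 | 5-(trimethylsilyl)pent-4-ynoic acid | OC(=O)CCC#C[Si](C)(C)C | starting material
3 | 5-(trimethylsilyl)pent-4-ynoyl chloride | ClC(=O)CCC#C[Si](C)(C)C | intermediate (not isolated)
4 | (5S)-2-methyl-5-(prop-1-en-2-yl)-6-[5-(trimethylsilyl)pent-4-ynoyl]cyclohex-2-en-1-one (C6 epimers and enol form) | O=C1C(C)=CC[C@H](C(C)=C)C1C(=O)CCC#C[Si](C)(C)C | intermediate
5 | (5R,6R)-2,6-dimethyl-5-(prop-1-en-2-yl)-6-[5-(trimethylsilyl)pent-4-ynoyl]cyclohex-2-en-1-one | O=C1C(C)=CC[C@H](C(C)=C)[C@]1(C)C(=O)CCC#C[Si](C)(C)C | intermediate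
6 | (5S,6R)-5-(1-hydroperoxy-1-methoxyethyl)-2,6-dimethyl-6-[5-(trimethylsilyl)pent-4-ynoyl]cyclohex-2-en-1-one (ketal carbon epimers) | O=C1C(C)=CC[C@H](C(C)(OC)OO)[C@]1(C)C(=O)CCC#C[Si](C)(C)C | intermediate (not isolated)
7 | (5S,6R)-5-[1-(acetylperoxy)-1-methoxyethyl]-2,6-dimethyl-6-[5-(trimethylsilyl)pent-4-ynoyl]cyclohex-2-en-1-one | O=C1C(C)=CC[C@H](C(C)(OC)OOC(C)=O)[C@]1(C)C(=O)CCC#C[Si](C)(C)C | intermediate (not isolated)
8 | (1S,2R)-2,4-dimethyl-3-oxo-2-[5-(trimethylsilyl)pent-4-ynoyl]cyclohex-4-en-1-yl acetate | O=C1C(C)=CC[C@H](OC(C)=O)[C@]1(C)C(=O)CCC#C[Si](C)(C)C | intermediate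
9 | (1S,2S)-2-[(1R)-1-hydroxy-5-(trimethylsilyl)pent-4-yn-1-yl]-2,4-dimethyl-3-oxocyclohex-4-en-1-yl acetate | O=C1C(C)=CC[C@H](OC(C)=O)[C@]1(C)[C@H](O)CCC#C[Si](C)(C)C | intermediate
10 | (5S,6S)-5-hydroxy-6-[(1R)-1-hydroxy-5-(trimethylsilyl)pent-4-yn-1-yl]-2,6-dimethylcyclohex-2-en-1-one | O=C1C(C)=CC[C@H](O)[C@]1(C)[C@H](O)CCC#C[Si](C)(C)C | intermediate (not isolated)
11 | (4R,4aS,8aS)-2,2,4a,6-tetramethyl-4-[4-(trimethylsilyl)but-3-yn-1-yl]-4a,8a-dihydro-4H-1,3-benzodioxin-5(8H)-one | O=C1C(C)=CC[C@H](OC2(C)C)[C@]1(C)[C@H](O2)CCC#C[Si](C)(C)C | intermediate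
12 | (4R,4aS,6S,7S,8aS)-6,7-epoxy-2,2,4a,6-tetramethyl-4-[4-(trimethylsilyl)but-3-yn-1-yl]hexahydro-4H-1,3-benzodioxin-5-one (epoxide on the β face) | O=C1[C@@]2(C)O[C@H]2C[C@H](OC3(C)C)[C@]1(C)[C@H](O3)CCC#C[Si](C)(C)C | intermediate
13 | hydrazone of epoxy ketone 12 (C=N–NH2 at the former ketone carbon) | NN=C1[C@@]2(C)O[C@H]2C[C@H](OC3(C)C)[C@]1(C)[C@H](O3)CCC#C[Si](C)(C)C | intermediate (not isolated)
14 | (4R,4aS,7S,8aS)-2,2,4a,6-tetramethyl-4-[4-(trimethylsilyl)but-3-yn-1-yl]-4a,7,8,8a-tetrahydro-4H-1,3-benzodioxin-7-ol | C1=C(C)[C@@H](O)C[C@H](OC2(C)C)[C@]1(C)[C@H](O2)CCC#C[Si](C)(C)C | intermediate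
15 | 4-(chloroacetyl)morpholine, 2-chloro-1-(morpholin-4-yl)ethan-1-one | ClCC(=O)N1CCOCC1 | starting material
16 | 1-(morpholin-4-yl)-2-{[(4R,4aS,7S,8aS)-2,2,4a,6-tetramethyl-4-[4-(trimethylsilyl)but-3-yn-1-yl]-4a,7,8,8a-tetrahydro-4H-1,3-benzodioxin-7-yl]oxy}ethan-1-one | C1=C(C)[C@@H](OCC(=O)N3CCOCC3)C[C@H](OC2(C)C)[C@]1(C)[C@H](O2)CCC#C[Si](C)(C)C | intermediate
17 | lithium (1R)-2-(morpholin-4-yl)-2-oxo-1-[(4R,4aS,5S,8aS)-2,2,4a,6-tetramethyl-4-[4-(trimethylsilyl)but-3-yn-1-yl]-4a,5,8,8a-tetrahydro-4H-1,3-benzodioxin-5-yl]ethan-1-olate | O=C(N3CCOCC3)[C@H]([O-])[C@H]1C(C)=CC[C@H](OC2(C)C)[C@]1(C)[C@H](O2)CCC#C[Si](C)(C)C.[Li+] | intermediate (not isolated)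
18 | (2R)-2-(methoxymethoxy)-1-(morpholin-4-yl)-2-[(4R,4aS,5S,8aS)-2,2,4a,6-tetramethyl-4-[4-(trimethylsilyl)but-3-yn-1-yl]-4a,5,8,8a-tetrahydro-4H-1,3-benzodioxin-5-yl]ethan-1-one | O=C(N3CCOCC3)[C@H](OCOC)[C@H]1C(C)=CC[C@H](OC2(C)C)[C@]1(C)[C@H](O2)CCC#C[Si](C)(C)C | intermediate
19 | (1R)-1-(methoxymethoxy)-1-[(4R,4aS,5S,8aS)-2,2,4a,6-tetramethyl-4-[4-(trimethylsilyl)but-3-yn-1-yl]-4a,5,8,8a-tetrahydro-4H-1,3-benzodioxin-5-yl]but-3-en-2-one | C=CC(=O)[C@H](OCOC)[C@H]1C(C)=CC[C@H](OC2(C)C)[C@]1(C)[C@H](O2)CCC#C[Si](C)(C)C | intermediate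
20 | methyl propanoate | CCC(=O)OC | starting material
21 | methyl (2R,3R,4R)-3-ethenyl-3-hydroxy-4-(methoxymethoxy)-2-methyl-4-[(4R,4aS,5S,8aS)-2,2,4a,6-tetramethyl-4-[4-(trimethylsilyl)but-3-yn-1-yl]-4a,5,8,8a-tetrahydro-4H-1,3-benzodioxin-5-yl]butanoate | COC(=O)[C@H](C)[C@](O)(C=C)[C@H](OCOC)[C@H]1C(C)=CC[C@H](OC2(C)C)[C@]1(C)[C@H](O2)CCC#C[Si](C)(C)C | intermediate (not isolated)
22 | (2R,3R,4R)-4-[(4R,4aS,5S,8aS)-4-(but-3-yn-1-yl)-2,2,4a,6-tetramethyl-4a,5,8,8a-tetrahydro-4H-1,3-benzodioxin-5-yl]-3-ethenyl-3-hydroxy-4-(methoxymethoxy)-2-methylbutanoic acid | OC(=O)[C@H](C)[C@](O)(C=C)[C@H](OCOC)[C@H]1C(C)=CC[C@H](OC2(C)C)[C@]1(C)[C@H](O2)CCC#C | intermediate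
23 | (2R,3R,4R)-3-ethenyl-3-hydroxy-4-(methoxymethoxy)-2-methyl-4-[(4R,4aS,5S,8aS)-2,2,4a,6-tetramethyl-4-(3-methylidenepent-4-en-1-yl)-4a,5,8,8a-tetrahydro-4H-1,3-benzodioxin-5-yl]butanoic acid | OC(=O)[C@H](C)[C@](O)(C=C)[C@H](OCOC)[C@H]1C(C)=CC[C@H](OC2(C)C)[C@]1(C)[C@H](O2)CCC(=C)C=C | intermediate (not isolated)
24 | (1S,2R,6Z,8R,9R,10S,14S,17R)-8-hydroxy-2,14-(isopropylidenedioxy)-9-(methoxymethoxy)briara-5(16),6,11-trien-19-oic acid | C=C1/C=C\[C@@](O)([C@@H](C)C(O)=O)[C@H](OCOC)[C@H]2C(C)=CC[C@H](OC3(C)C)[C@]2(C)[C@H](O3)CC1 | intermediate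
25 | (1S,2R,5E,7S,8R,9R,10S,14S,17R)-16-acetoxy-8-hydroxy-2,14-(isopropylidenedioxy)-9-(methoxymethoxy)briara-5,11-dien-19,7-olide | CC(=O)OC/C1=C/[C@@H]2OC(=O)[C@H](C)[C@@]2(O)[C@H](OCOC)[C@H]2C(C)=CC[C@H](OC3(C)C)[C@]2(C)[C@H](O3)CC1 | intermediate
26 | (1S,2R,5E,7S,8R,9R,10S,14S,17R)-16-acetoxy-2,8,14-trihydroxy-9-(methoxymethoxy)briara-5,11-dien-19,7-olide | CC(=O)OC/C1=C/[C@@H]2OC(=O)[C@H](C)[C@@]2(O)[C@H](OCOC)[C@H]2C(C)=CC[C@H](O)[C@]2(C)[C@H](O)CC1 | intermediate
27 | (1S,2R,5E,7S,8R,9R,10S,14S,17R)-2,14,16-triacetoxy-8-hydroxy-9-(methoxymethoxy)briara-5,11-dien-19,7-olide | CC(=O)OC/C1=C/[C@@H]2OC(=O)[C@H](C)[C@@]2(O)[C@H](OCOC)[C@H]2C(C)=CC[C@H](OC(C)=O)[C@]2(C)[C@H](OC(C)=O)CC1 | intermediate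
28 | CNP0322315.2, (1S,2R,5E,7S,8R,9R,10S,14S,17R)-2,14,16-triacetoxy-8,9-dihydroxybriara-5,11-dien-19,7-olide | CC(=O)OC/C1=C/[C@@H]2OC(=O)[C@H](C)[C@@]2(O)[C@H](O)[C@H]2C(C)=CC[C@H](OC(C)=O)[C@]2(C)[C@H](OC(C)=O)CC1 | target

**Step count and risks**

Total step count: 16. Longest linear sequence: 16 steps from (S)-carvone (the route is fully linear; the acid chloride for step 1 is made and used in the same operation).

Three steps most likely to fail:

Step 7 (Wharton transposition). Hydrazone formation at a ketone flanked by two fully substituted carbons may stall. The fallback sets out from 12 and comes back at 14. Reduce the ketone with LiBH4 (THF, 0 °C; hydride is far smaller than hydrazine) to the epoxy alcohol F1. Convert it with MsCl and Et3N into the epoxy mesylate F2. Treat F2 with Cp2TiCl (made from Cp2TiCl2 and zinc dust, THF): the epoxide opens homolytically at C11, a second Cp2TiCl captures the tertiary radical, and β-elimination of mesylate gives 14 with the C12 hydroxyl and its configuration unchanged.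

Step 12 (ring B closure). A ten-membered ring must close next to the fully substituted C8 carbinol. The fallback sets out from 19 and comes back at 24; it closes the ring before C8 is made quaternary. Remove the silyl group of 19 (AgNO3 cat., acetone–H2O) to give the terminal ynenone F3. Ethylene cross-enyne metathesis gives the butadienyl enone F4, which ring-closes on the unhindered, electron-poor vinyl ketone (second-generation Hoveyda–Grubbs catalyst RuCl2(H2IMes)(=CH-C6H4-2-O-i-Pr), toluene, 80 °C) to the macrocyclic dienone F5. The aldol of step 11 on F5 (LiN(i-Pr)2, 20, −78 °C; chelation through the C9 MOM ether, now on a ring-constrained ketone) gives the methyl ester F6, and LiOH converts it into 24.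

Step 13 (the proposed new palladium step). Regiochemistry, lactone ring fusion or olefin geometry could go wrong. The fallback uses known chemistry, sets out from 24 and comes back at 25. Iodolactonisation (I2, NaHCO3, MeCN, 0 °C) gives the 16-iodo lactone F7: conjugate 1,4-halolactonisation of dienoic acids is known, and any 1,2-adduct with iodine at C6 equilibrates to the primary allylic iodide. AgOAc in AcOH then replaces iodide by acetate to give 25.

**Further compounds**

F1 | step 7 | epoxy alcohol (ketone of 12 reduced to the carbinol, either epimer) | OC1[C@@]2(C)O[C@H]2C[C@H](OC3(C)C)[C@]1(C)[C@H](O3)CCC#C[Si](C)(C)C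
F2 | step 7 | epoxy mesylate (methanesulfonate of F1) | CS(=O)(=O)OC1[C@@]2(C)O[C@H]2C[C@H](OC3(C)C)[C@]1(C)[C@H](O3)CCC#C[Si](C)(C)C
F3 | step 12 | terminal ynenone (19 without the silyl group) | C=CC(=O)[C@H](OCOC)[C@H]1C(C)=CC[C@H](OC2(C)C)[C@]1(C)[C@H](O2)CCC#C
F4 | step 12 | butadienyl enone (2-substituted butadiene from F3 and ethylene) | C=CC(=O)[C@H](OCOC)[C@H]1C(C)=CC[C@H](OC2(C)C)[C@]1(C)[C@H](O2)CCC(=C)C=C
F5 | step 12 | macrocyclic dienone (ring B closed, C8 ketone, Z-C6=C7, exocyclic C5=C16) | C=C1/C=C\C(=O)[C@H](OCOC)[C@H]2C(C)=CC[C@H](OC3(C)C)[C@]2(C)[C@H](O3)CC1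
F6 | step 12 | methyl ester of 24 | C=C1/C=C\[C@@](O)([C@@H](C)C(=O)OC)[C@H](OCOC)[C@H]2C(C)=CC[C@H](OC3(C)C)[C@]2(C)[C@H](O3)CC1
F7 | step 13 | 16-iodo lactone (25 with iodine in place of the 16-acetoxy group) | IC/C1=C/[C@@H]2OC(=O)[C@H](C)[C@@]2(O)[C@H](OCOC)[C@H]2C(C)=CC[C@H](OC3(C)C)[C@]2(C)[C@H](O3)CC1
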